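**Plan**

- Retrosynthesis: after removal of the ring A silyl group, ring B is cut at C3'–C4' and C1'–C6'. This releases C4'–C5'–C6' as malonyl dichloride and leaves C1'–C2'–C3' with the C3' prenyl group as a 1,3-bis(trimethylsilyloxy)diene.
- Enabling feature: ring B (C1' aroyl, C2' OH, C3' prenyl, C4' OH, C5' H, C6' OH) is a phloroglucinol, a masked cyclohexane-1,3,5-trione. C1'–C2'–C3' plus the prenyl chain is the carbon chain of 6-methylhept-5-en-2-one, and C1' is also α to the benzophenone carbonyl.
- Further cuts: the diene goes back to a 1,3-diketone, the diketone to an aldol (then oxidation) between the methyl ketone and 3-silyloxy-2-prenylbenzaldehyde, and the ring A aryl–prenyl bond to a Stille coupling on 2-bromo-3-hydroxybenzaldehyde.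
- Forward: ring A is bought intact, silylated and prenylated; the chain is joined by aldol addition and oxidised; the diketone is silylated twice; ring B, the only ring made, closes in the three-plus-three annulation; fluoride frees the last phenol.
- Stereochemistry: the target has no stereocentre and no stereodefined alkene. The aldol carbinol centre and the enol ether geometries are transient and need no control.

Key step: step 6

Abbreviations: prenyl = 3-methylbut-2-en-1-yl; TBS = tert-butyldimethylsilyl; TMS = trimethylsilyl.

Remark: 9 and 10 are drawn as single isomers for definiteness (silyl on the alkyl-side oxygen in 9; 1Z,3Z in 10); other regio- or stereoisomers would converge, because all these carbons become sp2 carbons of ring B or of the carbonyl group in 14.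

**Route**

Step 1
Reactants: 1 2-bromo-3-hydroxybenzaldehyde
Product: 2 2-bromo-3-(tert-butyldimethylsilyloxy)benzaldehyde
Conditions: TBSCl (1.2 equiv), imidazole (2.5 equiv), DMF, 0 °C to rt
Reagents that add atoms: tert-butyldimethylsilyl chloride (TBSCl), CC(C)(C)[Si](C)(C)Cl
Why: Imidazole-promoted O-silylation of a phenol is routine, and the aryl TBS ether should tolerate the neutral palladium coupling, the lithium enolate at −78 °C, IBX, silyl triflate/amine and the acid chloride that follow.

Step 2
Reactants: 2 2-bromo-3-(tert-butyldimethylsilyloxy)benzaldehyde; 3 tributyl(3-methylbut-2-en-1-yl)stannane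
Product: 4 3-(tert-butyldimethylsilyloxy)-2-prenylbenzaldehyde
Conditions: Pd(PPh3)4 (5 mol %), DMF, 90 °C
Reagents that add atoms: none
Why: In this Stille cross-coupling, zerovalent palladium inserts into the aryl bromide (activated by the ortho formyl group), the prenyl group is transferred from tin, and reductive elimination at the unsubstituted terminus of the η3-prenyl ligand should give the linear prenyl arene under neutral conditions that spare the aldehyde and the silyl ether.

Step 3
Reactants: 4 3-(tert-butyldimethylsilyloxy)-2-prenylbenzaldehyde; 5 6-methylhept-5-en-2-one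
Product: 7 (±)-1-[3-(tert-butyldimethylsilyloxy)-2-prenylphenyl]-1-hydroxy-7-methyloct-6-en-3-one, via lithium 6-methylhepta-1,5-dien-2-olate 6 (not isolated)
Conditions: LiN(iPr)2 (1.15 equiv), THF, −78 °C, then 5 (1.1 equiv); then 4, −78 °C; AcOH in THF at −78 °C
Reagents that add atoms: none
Why: Kinetic deprotonation of the methyl ketone at −78 °C gives the less substituted lithium enolate, which undergoes aldol addition to the non-enolisable aldehyde; the new carbinol centre forms racemic and uncontrolled, which does not matter because step 4 oxidises it away.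

Step 4
Reactants: 7 (±)-1-[3-(tert-butyldimethylsilyloxy)-2-prenylphenyl]-1-hydroxy-7-methyloct-6-en-3-one
Product: 8 1-[3-(tert-butyldimethylsilyloxy)-2-prenylphenyl]-7-methyloct-6-ene-1,3-dione
Conditions: IBX (3 equiv), EtOAc, 77 °C
Reagents that add atoms: none
Why: Oxidation of a β-hydroxy ketone to the β-diketone with the pentavalent iodine reagent IBX is a neutral alcohol oxidation that should stop at the 1,3-dicarbonyl stage and leave the trisubstituted alkenes and the aryl silyl ether untouched.

Step 5
Reactants: 8 1-[3-(tert-butyldimethylsilyloxy)-2-prenylphenyl]-7-methyloct-6-ene-1,3-dione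
Product: 10 (1Z,3Z)-1-[3-(tert-butyldimethylsilyloxy)-2-prenylphenyl]-7-methyl-1,3-bis(trimethylsilyloxy)octa-1,3,6-triene, via monosilyl enol ether 9 (not isolated)
Conditions: TMSOTf (2.3 equiv), Et3N (3 equiv), Et2O, 0 °C to rt; salts removed under argon, concentrated, used crude
Reagents that add atoms: trimethylsilyl trifluoromethanesulfonate (TMSOTf), C[Si](C)(C)OS(=O)(=O)C(F)(F)F
Why: Soft enolisation with a silyl triflate and a tertiary amine converts the β-diketone first into the 3-silyloxy enone 9 and then, by a second O-silylation with deprotonation of the only other enolisable position (the C4 methylene), into the 1,3-bis(silyloxy)diene; the aryl side has no α-hydrogen, so a single constitution should result.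

Step 6
Reactants: 10 (1Z,3Z)-1-[3-(tert-butyldimethylsilyloxy)-2-prenylphenyl]-7-methyl-1,3-bis(trimethylsilyloxy)octa-1,3,6-triene; 11 malonyl dichloride
Product: 14 [3-(tert-butyldimethylsilyloxy)-2-prenylphenyl](2,4,6-trihydroxy-3-prenylphenyl)methanone, via acyclic acid chloride 12 (not isolated), via cyclohexanetrione 13 (not isolated)
Conditions: 11 (1.05 equiv) added over 2 h to 10, CH2Cl2 (0.02 M), −78 °C to 20 °C; pH 7 phosphate buffer work-up
Reagents that add atoms: none
Why: Proposed new method: the terminal diene carbon C4 (the future C3'), the most nucleophilic site as in the known uncatalysed terminal C-acylation of 1,3-bis(silyl enol ethers) by acid chlorides, attacks one acyl chloride of 11 and the oxocarbenium ion loses Me3SiCl to give 12 (C3'–C4' bond); the silyl enol ether that remains on the aroyl side then attacks the tethered acyl chloride through its central carbon C1' with loss of a second Me3SiCl (C1'–C6' bond), and trione 13 enolises to the aromatic ring. The closest known reaction type is the Effenberger cyclisation, in which an enol ether or silyl enol ether of a ketone is C-acylated twice by malonyl dichloride to a cyclohexane-1,3,5-trione; new here is its use on an acyclic 1,3-bis(silyloxy)diene in which the second nucleophilic carbon is already present as a silyl enol ether. Ring B closes in a 6-exo-trig mode (6-(enolexo)-exo-trig), C1' adding to the acyl chloride carbon. No stereocentre results, since the two sp3 centres of 13 are lost on enolisation. The step needs terminal before central attack, which the cross-conjugated diene secures because C4 carries the largest HOMO coefficient, and C- over O-acylation in the ring closure, for which the retained C1' silyl enol ether, the absence of base and the irreversible aromatisation of 13 are relied on, with slow addition at high dilution to suppress intermolecular acylation. Only Me3SiCl is released and no HCl, so both prenyl groups and the aryl silyl ether should survive.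

Step 7
Reactants: 14 [3-(tert-butyldimethylsilyloxy)-2-prenylphenyl](2,4,6-trihydroxy-3-prenylphenyl)methanone
Product: 15 cudraphenone D, (3-hydroxy-2-prenylphenyl)(2,4,6-trihydroxy-3-prenylphenyl)methanone
Conditions: TBAF (1.2 equiv), AcOH (1.5 equiv), THF, 0 °C
Reagents that add atoms: none
Why: Fluoride-induced cleavage of an aryl silyl ether is fast at 0 °C, and the acetic acid buffer keeps the polyphenol protonated, so that neither prenyl group meets strong acid or base and no chroman should form.

**Compound list**

1 | 2-bromo-3-hydroxybenzaldehyde | O=Cc1cccc(O)c1Br | starting material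
2 | 2-bromo-3-(tert-butyldimethylsilyloxy)benzaldehyde | O=Cc1cccc(O[Si](C)(C)C(C)(C)C)c1Br | intermediate
3 | tributyl(3-methylbut-2-en-1-yl)stannane | CCCC[Sn](CCCC)(CCCC)CC=C(C)C | starting material
4 | 3-(tert-butyldimethylsilyloxy)-2-(3-methylbut-2-en-1-yl)benzaldehyde | O=Cc1cccc(O[Si](C)(C)C(C)(C)C)c1CC=C(C)C | intermediate
5 | 6-methylhept-5-en-2-one | CC(=O)CCC=C(C)C | starting material
6 | lithium 6-methylhepta-1,5-dien-2-olate (kinetic enolate of 5, not isolated) | [Li+].[O-]C(=C)CCC=C(C)C | intermediate
7 | (±)-1-[3-(tert-butyldimethylsilyloxy)-2-(3-methylbut-2-en-1-yl)phenyl]-1-hydroxy-7-methyloct-6-en-3-one (racemic) | CC(C)=CCCC(=O)CC(O)c1cccc(O[Si](C)(C)C(C)(C)C)c1CC=C(C)C | intermediate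
8 | 1-[3-(tert-butyldimethylsilyloxy)-2-(3-methylbut-2-en-1-yl)phenyl]-7-methyloct-6-ene-1,3-dione | CC(C)=CCCC(=O)CC(=O)c1cccc(O[Si](C)(C)C(C)(C)C)c1CC=C(C)C | intermediate
9 | (2Z)-1-[3-(tert-butyldimethylsilyloxy)-2-(3-methylbut-2-en-1-yl)phenyl]-7-methyl-3-(trimethylsilyloxy)octa-2,6-dien-1-one (not isolated) | C[Si](C)(C)O/C(CCC=C(C)C)=C\C(=O)c1cccc(O[Si](C)(C)C(C)(C)C)c1CC=C(C)C | intermediate
10 | (1Z,3Z)-1-[3-(tert-butyldimethylsilyloxy)-2-(3-methylbut-2-en-1-yl)phenyl]-7-methyl-1,3-bis(trimethylsilyloxy)octa-1,3,6-triene | C[Si](C)(C)O/C(c1cccc(O[Si](C)(C)C(C)(C)C)c1CC=C(C)C)=C\C(O[Si](C)(C)C)=C\CC=C(C)C | intermediate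
11 | malonyl dichloride (propanedioyl dichloride) | O=C(Cl)CC(=O)Cl | starting material
12 | (6Z)-7-[3-(tert-butyldimethylsilyloxy)-2-(3-methylbut-2-en-1-yl)phenyl]-4-(3-methylbut-2-en-1-yl)-3,5-dioxo-7-(trimethylsilyloxy)hept-6-enoyl chloride (racemic at C4, not isolated) | C[Si](C)(C)O/C(c1cccc(O[Si](C)(C)C(C)(C)C)c1CC=C(C)C)=C\C(=O)C(CC=C(C)C)C(=O)CC(=O)Cl | intermediate
13 | 2-[3-(tert-butyldimethylsilyloxy)-2-(3-methylbut-2-en-1-yl)benzoyl]-4-(3-methylbut-2-en-1-yl)cyclohexane-1,3,5-trione (mixture of stereoisomers and tautomers, not isolated) | O=C(c1cccc(O[Si](C)(C)C(C)(C)C)c1CC=C(C)C)C1C(=O)CC(=O)C(CC=C(C)C)C1=O | intermediate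
14 | [3-(tert-butyldimethylsilyloxy)-2-(3-methylbut-2-en-1-yl)phenyl][2,4,6-trihydroxy-3-(3-methylbut-2-en-1-yl)phenyl]methanone | CC(C)=CCc1c(O[Si](C)(C)C(C)(C)C)cccc1C(=O)c1c(O)cc(O)c(CC=C(C)C)c1O | intermediate
15 | cudraphenone D, [3-hydroxy-2-(3-methylbut-2-en-1-yl)phenyl][2,4,6-trihydroxy-3-(3-methylbut-2-en-1-yl)phenyl]methanone | CC(C)=CCc1c(O)cccc1C(=O)c1c(O)cc(O)c(CC=C(C)C)c1O | target

**Step count**

Total steps: 7. Longest linear sequence: 7 steps (1 to 15).

**Steps most likely to fail**

Step 6 (the step proposed as a new method). After the first acylation the ring may close through the enol oxygen at C2' instead of through carbon C1', or the second acyl chloride may be captured by another diene molecule and give oligomers. The fallback uses known chemistry and sets out from diene 10. 4-Hydroxy-2-pyranones are the usual products when silyl enol ethers meet malonyl dichloride, so the O-closed product would be accepted rather than fought. It is 6-{2-[3-(tert-butyldimethylsilyloxy)-2-prenylphenyl]-2-oxoethyl}-4-hydroxy-5-prenyl-2H-pyran-2-one F1, which would be isolated and heated with Mg(OMe)2 in MeOH. Methoxide should open the lactone to methyl 7-[3-(tert-butyldimethylsilyloxy)-2-prenylphenyl]-4-prenyl-3,5,7-trioxoheptanoate F2. The C6 carbanion of F2 (C1' of the target) then closes on the ester carbon in an intramolecular Claisen condensation, the established biomimetic conversion of 6-(2-oxoalkyl)-4-hydroxypyranones into acylphloroglucinols, and forms the same C1'–C6' bond. The aryl silyl ether is expected to be methanolysed under these conditions, so this sequence comes back to the route at the target 15 and step 7 falls away.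

Step 2. The prenyl group may couple through its γ-terminus, giving the 1,1-dimethylallyl arene, or transmetalation may be slow at the bromide flanked by two ortho substituents. The fallback sets out from bromide 2. Stille coupling with allyltributylstannane (Pd(PPh3)4, toluene, 100 °C), whose two allyl termini are equivalent, should give 2-allyl-3-(tert-butyldimethylsilyloxy)benzaldehyde F3. Olefin cross-metathesis of F3 with excess 2-methylbut-2-ene (second-generation Grubbs catalyst, RuCl2(=CHPh)(PCy3)(H2IMes), CH2Cl2, 40 °C) then builds the trisubstituted alkene and returns to the route at aldehyde 4.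

Step 5. The second silylation may stall at the monosilyl stage, or the bis(silyloxy)diene may lose a silyl group to adventitious acid from residual ammonium triflate during isolation. The fallback sets out from diketone 8 and separates the two silylations, using a different mode of enolisation for the second. TMSCl/Et3N (pentane, rt) gives the monosilyl enol ether 9, which is freed from the ammonium salt by filtration and concentrated. LiN(iPr)2 in THF at −78 °C then removes a C4 proton to give lithium (1Z,3Z)-1-[3-(tert-butyldimethylsilyloxy)-2-prenylphenyl]-7-methyl-3-(trimethylsilyloxy)octa-1,3,6-trien-1-olate F4. O-Silylation of F4 with TMSCl and filtration from pentane return to the route at diene 10.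

**Further compounds**

F1 | step 6 | 6-{2-[3-(tert-butyldimethylsilyloxy)-2-(3-methylbut-2-en-1-yl)phenyl]-2-oxoethyl}-4-hydroxy-5-(3-methylbut-2-en-1-yl)-2H-pyran-2-one | O=C(Cc1oc(=O)cc(O)c1CC=C(C)C)c1cccc(O[Si](C)(C)C(C)(C)C)c1CC=C(C)C
F2 | step 6 | methyl 7-[3-(tert-butyldimethylsilyloxy)-2-(3-methylbut-2-en-1-yl)phenyl]-4-(3-methylbut-2-en-1-yl)-3,5,7-trioxoheptanoate | COC(=O)CC(=O)C(CC=C(C)C)C(=O)CC(=O)c1cccc(O[Si](C)(C)C(C)(C)C)c1CC=C(C)C
F3 | step 2 | 2-allyl-3-(tert-butyldimethylsilyloxy)benzaldehyde | C=CCc1c(O[Si](C)(C)C(C)(C)C)cccc1C=O
F4 | step 5 | lithium (1Z,3Z)-1-[3-(tert-butyldimethylsilyloxy)-2-(3-methylbut-2-en-1-yl)phenyl]-7-methyl-3-(trimethylsilyloxy)octa-1,3,6-trien-1-olate | [Li+].[O-]/C(c1cccc(O[Si](C)(C)C(C)(C)C)c1CC=C(C)C)=C\C(O[Si](C)(C)C)=C\CC=C(C)C
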